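**Retrosynthetic overview**
1. Target ⇒ angelate ester at the side-chain carbinol C1′ (made last), C3 acetate and acrylate methyl ester ⇒ a cis-fused α-methylene γ-lactone spanning the C3 oxygen and the C2 side chain (opened by saponification, O-methylation and acetylation) ⇒ the tertiary α-hydroxy lactone (dehydration).
2. Key disconnection, a formal (3+2) annulation: bonds C3–C3a and O1–C2 are cut to give 4-[(1S)-1-silyloxyethyl]phenol and methyl (2R,3R)-3-formyl-2-methyloxirane-2-carboxylate.
3. Feature used: the benzene ring (ring A) carries its only side chain at C5, para to O1, so para attack is blocked and the two ortho carbons of the phenol are equivalent; in the dihydrofuran ring (ring B) the carbinol carbon C3 and the ether carbon C2 are the carbonyl and α-carbons of a 2,3-epoxy aldehyde, whose methyl-bearing carbon is the acrylate α-carbon in hydrated form.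
4. Ring order: ring A is bought (4′-hydroxyacetophenone); ring B closes in the key step; a γ-lactone (ring C) forms in the same pot, carries the tertiary carbinol through the dehydration and is opened in step 10.
5. Fragments: the phenol by asymmetric transfer hydrogenation (sets C1′); the epoxy aldehyde by Wittig olefination, acetal hydrolysis and aminocatalytic epoxidation (sets C2); C3 is set in the key step.

Key step: step 8

**Remarks on the chemistry (assumptions)**
- The absolute sense of the aminocatalytic epoxidation is taken from the steric shielding model of the E-configured iminium ion (attack on the face remote from the diaryl(silyloxy)methyl group). The configuration of the epoxy aldehyde would be checked before the key step; the enantiomeric catalyst is equally accessible.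
- The open dihydroxy ester formed by the annulation has its C3 hydroxyl and the ester cis on a five-membered ring. It is expected to lactonise under the base that generates the phenoxide, so the γ-lactone is taken as the isolated product. The lactone is then used to advantage: its only free hydroxyl is the tertiary one, and its rigid cis fusion directs the dehydration to the methyl group.
- In 13 and 14 the ring carbon that becomes C2 of the target is named R (3aR in the lactone) although its geometry is that of the (2S) target, because the carbinol-bearing side-chain carbon then outranks C3.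

**Route**

Step 1
Reactants: 1 4′-hydroxyacetophenone
Product: 2 1-[4-(tert-butyldimethylsilyloxy)phenyl]ethanone
Conditions: TBSCl, imidazole, DMF, rt
Reagents that add atoms: tert-butyldimethylsilyl chloride, CC(C)(C)[Si](C)(C)Cl
Why: Imidazole-promoted O-silylation masks the acidic phenol so that the ketone behaves as a neutral 4-alkoxy-type acetophenone in the reduction that follows.

Step 2
Reactants: 2 1-[4-(tert-butyldimethylsilyloxy)phenyl]ethanone
Product: 3 (1S)-1-[4-(tert-butyldimethylsilyloxy)phenyl]ethanol
Conditions: RuCl(p-cymene)[(S,S)-TsDPEN] (1 mol%), HCO2H/Et3N (5:2), rt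
Reagents that add atoms: none
Why: Noyori asymmetric transfer hydrogenation of an aryl methyl ketone, in which the (S,S)-TsDPEN ruthenium hydride delivers hydride through the six-membered bifunctional transition state to give the (S)-carbinol, irreversibly because formic acid is the reductant.

Step 3
Reactants: 3 (1S)-1-[4-(tert-butyldimethylsilyloxy)phenyl]ethanol
Product: 4 tert-butyl{4-[(1S)-1-(tert-butyldimethylsilyloxy)ethyl]phenoxy}dimethylsilane
Conditions: TBSCl, imidazole, DMF, rt
Reagents that add atoms: tert-butyldimethylsilyl chloride, CC(C)(C)[Si](C)(C)Cl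
Why: Standard silyl ether formation at the secondary benzylic alcohol under non-ionising conditions, so the stereocentre is untouched.

Step 4
Reactants: 4 tert-butyl{4-[(1S)-1-(tert-butyldimethylsilyloxy)ethyl]phenoxy}dimethylsilane
Product: 5 4-[(1S)-1-(tert-butyldimethylsilyloxy)ethyl]phenol
Conditions: K2CO3, MeOH, rt
Reagents that add atoms: none
Why: Methanolic carbonate cleaves aryl silyl ethers much faster than alkyl silyl ethers (phenoxide is the better leaving group), so only the phenol should be released.

Step 5
Reactants: 6 2,2-dimethoxyacetaldehyde; 7 methyl 2-(triphenylphosphoranylidene)propanoate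
Product: 8 methyl (2E)-4,4-dimethoxy-2-methylbut-2-enoate
Conditions: 6 (60% aq.), CH2Cl2, rt
Reagents that add atoms: none
Why: Wittig olefination with a stabilised α-methyl ylide should give the (E)-trisubstituted enoate, with the ester trans to the acetal carbon.

Step 6
Reactants: 8 methyl (2E)-4,4-dimethoxy-2-methylbut-2-enoate
Product: 9 methyl (2E)-2-methyl-4-oxobut-2-enoate
Conditions: TsOH·H2O (cat.), acetone/H2O, rt
Reagents that add atoms: water, O
Why: Acid-catalysed acetal hydrolysis; the (E)-geometry (formyl trans to the ester) is the thermodynamically preferred one and should be retained.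

Step 7
Reactants: 9 methyl (2E)-2-methyl-4-oxobut-2-enoate
Product: 10 methyl (2R,3R)-3-formyl-2-methyloxirane-2-carboxylate
Conditions: (R)-2-{bis[3,5-bis(trifluoromethyl)phenyl](trimethylsilyloxy)methyl}pyrrolidine (10 mol%), 35% aq. H2O2, CH2Cl2, rt
Reagents that add atoms: hydrogen peroxide, OO
Why: Iminium-activated nucleophilic epoxidation of an enal, in which H2O2 adds to the β-carbon of the E-iminium ion on the face remote from the diaryl(silyloxy)methyl group and the resulting enamine closes onto the O–O bond, so the alkene geometry is carried into the trans-epoxide and both centres (2R,3R) are set by the catalyst.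

Step 8
Reactants: 5 4-[(1S)-1-(tert-butyldimethylsilyloxy)ethyl]phenol; 10 methyl (2R,3R)-3-formyl-2-methyloxirane-2-carboxylate
Product: 14 (3R,3aR,8bS)-7-[(1S)-1-(tert-butyldimethylsilyloxy)ethyl]-3-hydroxy-3-methyl-3a,8b-dihydrofuro[3,2-b][1]benzofuran-2(3H)-one, via titanium phenoxide 11 (not isolated), via anti epoxy alcohol adduct 12 (not isolated), via dihydroxy ester 13 (not isolated)
Conditions: Ti(OiPr)4 (1.1 equiv), toluene, rt, then iPrOH removed in vacuo; 10, toluene, −20 °C → rt; then MeOH, K2CO3, 0 °C → rt
Reagents that add atoms: none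
Why: Proposed new method: the aryloxytitanium triisopropoxide 11 binds the formyl oxygen of 10 and delivers its ortho carbon through a six-membered cyclic transition state (bond C3–C3a), and rearomatisation gives the titanium-bound salicyl alcohol 12; the closest known reactions are the ortho-specific hydroxyalkylation of titanium and magnesium phenoxides with α-oxygenated aldehydes and the base-induced cyclisation of ortho-(epoxyalkyl)phenols to 2-(1-hydroxyalkyl)-2,3-dihydrobenzofurans, while the tandem on an epoxy aldehyde is untested. The new C3 carbinol centre is set by Felkin–Anh/Cornforth addition anti to the epoxide C–O bond, reinforced by the methyl group cis to the formyl group; the weakly Lewis acidic, monodentate Ti(OiPr)3 centre is chosen because it should not chelate the epoxide oxygen, whereas a magnesium phenoxide could and would then lead to the syn adduct and the trans ring. After methanolysis of the Ti–O bonds the potassium phenoxide opens the epoxide at the secondary carbon remote from the ester in a 5-exo-tet closure with inversion (bond O1–C2), which turns the anti adduct into the 2,3-cis dihydrobenzofuran 13; the competing 6-endo attack would have to occur at a quaternary carbon α to the ester. Because the C3 hydroxyl and the ester are cis on ring B, 13 should lactonise under the same conditions (5-exo-trig acyl substitution) to the cis-fused γ-lactone 14; a 2,3-trans by-product cannot lactonise and would stay as an open diol ester that is removed by chromatography. Site selectivity on the arene needs no control, since the para position is blocked and both ortho positions are equivalent, and carbonate ionises the phenol but not the secondary alcohol, which should suppress Payne rearrangement.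

Step 9
Reactants: 14 (3R,3aR,8bS)-7-[(1S)-1-(tert-butyldimethylsilyloxy)ethyl]-3-hydroxy-3-methyl-3a,8b-dihydrofuro[3,2-b][1]benzofuran-2(3H)-one
Product: 15 (3aS,8bS)-7-[(1S)-1-(tert-butyldimethylsilyloxy)ethyl]-3-methylidene-3a,8b-dihydrofuro[3,2-b][1]benzofuran-2(3H)-one
Conditions: Burgess reagent (MeO2CN–SO2NEt3 inner salt, 2 equiv), toluene, 50 → 70 °C
Reagents that add atoms: none
Why: Burgess dehydration, in which the only free hydroxyl of 14 is converted into its sulfamate ester and this fragments by thermal syn-elimination; in the cis-fused lactone the tertiary oxygen is trans to H-3a, so only the methyl hydrogens are within reach and the exocyclic methylene should form without the endocyclic isomer, while C3a and C8b are untouched.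

Step 10
Reactants: 15 (3aS,8bS)-7-[(1S)-1-(tert-butyldimethylsilyloxy)ethyl]-3-methylidene-3a,8b-dihydrofuro[3,2-b][1]benzofuran-2(3H)-one
Product: 18 methyl 2-[(2S,3S)-3-acetoxy-5-[(1S)-1-(tert-butyldimethylsilyloxy)ethyl]-2,3-dihydro-1-benzofuran-2-yl]prop-2-enoate, via lithium hydroxy acrylate 16 (not isolated), via hydroxy acrylate methyl ester 17 (not isolated)
Conditions: LiOH·H2O (1.05 equiv), THF/H2O, 0 °C; evaporate; MeI, DMF, rt; excess MeI removed; Ac2O, pyridine, 0 °C → rt
Reagents that add atoms: lithium hydroxide, [Li+].[OH-]; iodomethane, CI; acetic anhydride, CC(=O)OC(C)=O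
Why: Saponification opens the α-methylene lactone at its acyl carbon, SN2 O-methylation of the carboxylate in the absence of any alkoxide gives the hydroxy acrylate ester 17 under neutral conditions, and acetylation in pyridine caps the secondary C3 hydroxyl at once, which blocks relactonisation without breaking a C–O bond at a stereocentre; DMAP is left out so that no nucleophilic catalyst adds to the acrylate.

Step 11
Reactants: 18 methyl 2-[(2S,3S)-3-acetoxy-5-[(1S)-1-(tert-butyldimethylsilyloxy)ethyl]-2,3-dihydro-1-benzofuran-2-yl]prop-2-enoate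
Product: 19 methyl 2-[(2S,3S)-3-acetoxy-5-[(1S)-1-hydroxyethyl]-2,3-dihydro-1-benzofuran-2-yl]prop-2-enoate
Conditions: Bu4NF, AcOH (1:1), THF, 0 °C → rt
Reagents that add atoms: none
Why: Fluoride-mediated desilylation buffered with acetic acid keeps the medium near neutral, so the acetate, the acrylate and the configuration of the electron-rich benzylic carbinol should survive.

Step 12
Reactants: 19 methyl 2-[(2S,3S)-3-acetoxy-5-[(1S)-1-hydroxyethyl]-2,3-dihydro-1-benzofuran-2-yl]prop-2-enoate; 20 angelic acid
Product: 22 (1S)-1-[(2S,3S)-3-acetoxy-2-(3-methoxy-3-oxoprop-1-en-2-yl)-2,3-dihydro-1-benzofuran-5-yl]ethyl (2Z)-2-methylbut-2-enoate, via mixed anhydride 21 (not isolated)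
Conditions: 20, 2,4,6-Cl3C6H2COCl, Et3N, toluene, rt; then 19, toluene, 70 °C
Reagents that add atoms: none
Why: Yamaguchi esterification, in which the alcohol attacks the less hindered angeloyl carbonyl of the mixed anhydride with retention at the carbinol carbon, and the absence of DMAP avoids the addition–elimination pathway that isomerises the (Z)-angelate to the (E)-tiglate.

**Compound list**
1 | 4′-hydroxyacetophenone | CC(=O)c1ccc(O)cc1 | starting material
2 | 1-[4-(tert-butyldimethylsilyloxy)phenyl]ethanone | CC(=O)c1ccc(O[Si](C)(C)C(C)(C)C)cc1 | intermediate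
3 | (1S)-1-[4-(tert-butyldimethylsilyloxy)phenyl]ethanol | C[C@H](O)c1ccc(O[Si](C)(C)C(C)(C)C)cc1 | intermediate
4 | tert-butyl{4-[(1S)-1-(tert-butyldimethylsilyloxy)ethyl]phenoxy}dimethylsilane | C[C@H](O[Si](C)(C)C(C)(C)C)c1ccc(O[Si](C)(C)C(C)(C)C)cc1 | intermediate
5 | 4-[(1S)-1-(tert-butyldimethylsilyloxy)ethyl]phenol | C[C@H](O[Si](C)(C)C(C)(C)C)c1ccc(O)cc1 | intermediate
6 | 2,2-dimethoxyacetaldehyde | COC(OC)C=O | starting material
7 | methyl 2-(triphenylphosphoranylidene)propanoate | COC(=O)C(C)=P(c1ccccc1)(c1ccccc1)c1ccccc1 | starting material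
8 | methyl (2E)-4,4-dimethoxy-2-methylbut-2-enoate | COC(OC)/C=C(\C)C(=O)OC | intermediate
9 | methyl (2E)-2-methyl-4-oxobut-2-enoate | O=C/C=C(\C)C(=O)OC | intermediate
10 | methyl (2R,3R)-3-formyl-2-methyloxirane-2-carboxylate (formyl trans to the ester) | O=C[C@@H]1O[C@@]1(C)C(=O)OC | intermediate
11 | {4-[(1S)-1-(tert-butyldimethylsilyloxy)ethyl]phenoxy}tri(propan-2-yloxy)titanium | CC(C)O[Ti](OC(C)C)(OC(C)C)Oc1ccc(cc1)[C@H](C)O[Si](C)(C)C(C)(C)C | intermediate
12 | methyl (2R,3S)-3-[(S)-{5-[(1S)-1-(tert-butyldimethylsilyloxy)ethyl]-2-hydroxyphenyl}(hydroxy)methyl]-2-methyloxirane-2-carboxylate (anti adduct, formed as its titanium alkoxide) | Oc1ccc([C@H](C)O[Si](C)(C)C(C)(C)C)cc1[C@H](O)[C@@H]1O[C@@]1(C)C(=O)OC | intermediate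
13 | methyl (2R)-2-hydroxy-2-[(2R,3S)-3-hydroxy-5-[(1S)-1-(tert-butyldimethylsilyloxy)ethyl]-2,3-dihydro-1-benzofuran-2-yl]propanoate (2,3-cis) | COC(=O)[C@](C)(O)[C@@H]1Oc2ccc([C@H](C)O[Si](C)(C)C(C)(C)C)cc2[C@@H]1O | intermediate
14 | (3R,3aR,8bS)-7-[(1S)-1-(tert-butyldimethylsilyloxy)ethyl]-3-hydroxy-3-methyl-3a,8b-dihydrofuro[3,2-b][1]benzofuran-2(3H)-one (cis-fused lactone of 13) | O=C3[C@](C)(O)[C@@H]1Oc2ccc([C@H](C)O[Si](C)(C)C(C)(C)C)cc2[C@@H]1O3 | intermediate
15 | (3aS,8bS)-7-[(1S)-1-(tert-butyldimethylsilyloxy)ethyl]-3-methylidene-3a,8b-dihydrofuro[3,2-b][1]benzofuran-2(3H)-one (cis-fused α-methylene lactone) | O=C3C(=C)[C@@H]1Oc2ccc([C@H](C)O[Si](C)(C)C(C)(C)C)cc2[C@@H]1O3 | intermediate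
16 | lithium 2-[(2S,3S)-5-[(1S)-1-(tert-butyldimethylsilyloxy)ethyl]-3-hydroxy-2,3-dihydro-1-benzofuran-2-yl]prop-2-enoate | [Li+].[O-]C(=O)C(=C)[C@@H]1Oc2ccc([C@H](C)O[Si](C)(C)C(C)(C)C)cc2[C@@H]1O | intermediate
17 | methyl 2-[(2S,3S)-5-[(1S)-1-(tert-butyldimethylsilyloxy)ethyl]-3-hydroxy-2,3-dihydro-1-benzofuran-2-yl]prop-2-enoate | C=C(C(=O)OC)[C@@H]1Oc2ccc([C@H](C)O[Si](C)(C)C(C)(C)C)cc2[C@@H]1O | intermediate
18 | methyl 2-[(2S,3S)-3-acetoxy-5-[(1S)-1-(tert-butyldimethylsilyloxy)ethyl]-2,3-dihydro-1-benzofuran-2-yl]prop-2-enoate | C=C(C(=O)OC)[C@@H]1Oc2ccc([C@H](C)O[Si](C)(C)C(C)(C)C)cc2[C@@H]1OC(C)=O | intermediate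
19 | methyl 2-[(2S,3S)-3-acetoxy-5-[(1S)-1-hydroxyethyl]-2,3-dihydro-1-benzofuran-2-yl]prop-2-enoate | C=C(C(=O)OC)[C@@H]1Oc2ccc([C@H](C)O)cc2[C@@H]1OC(C)=O | intermediate
20 | angelic acid, (2Z)-2-methylbut-2-enoic acid | C/C=C(/C)C(=O)O | starting material
21 | (2Z)-2-methylbut-2-enoic 2,4,6-trichlorobenzoic anhydride | C/C=C(/C)C(=O)OC(=O)c1c(Cl)cc(Cl)cc1Cl | intermediate
22 | (1S)-1-[(2S,3S)-3-acetoxy-2-(3-methoxy-3-oxoprop-1-en-2-yl)-2,3-dihydro-1-benzofuran-5-yl]ethyl (2Z)-2-methylbut-2-enoate | C=C(C(=O)OC)[C@@H]1Oc2ccc([C@H](C)OC(=O)/C(C)=C\C)cc2[C@@H]1OC(C)=O | target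

**Step count**
Total: 12 steps (4 to the phenol, 3 to the epoxy aldehyde, 5 from the union onwards). Longest linear sequence: 9 steps (steps 1–4 and 8–12, from 1 to 22).

**Steps most likely to fail, with fallbacks**

Step 8 (key step). The ortho carbon of a phenoxide activated only by a para alkyl group may attack the formyl group too slowly, so that hemiacetal formation at oxygen or hydride transfer from an isopropoxide ligand takes over. Facial control may erode towards the syn adduct. In the basic stage, Payne rearrangement or ortho-quinone methide formation may compete with the 5-exo closure. The fallback uses known aryl–metal chemistry, sets out from 5 and rejoins the route at 12. Compound 5 is brominated ortho to the hydroxyl (NBS, cat. iPr2NH, CH2Cl2, 0 °C) to 2-bromo-4-[(1S)-1-(tert-butyldimethylsilyloxy)ethyl]phenol F1 and O-allylated (allyl bromide, K2CO3, acetone) to 1-(allyloxy)-2-bromo-4-[(1S)-1-(tert-butyldimethylsilyloxy)ethyl]benzene F2. Bromine–lithium exchange (n-BuLi, THF, −78 °C) gives the aryllithium F3, and transmetalation with ClTi(OiPr)3 gives the aryltitanium triisopropoxide F4. This non-chelating reagent should add only to the formyl group of 10, in the Felkin–Anh sense, to give the O-allyl anti adduct F5. Deallylation with Pd(PPh3)4 (zerovalent palladium) and morpholine in THF releases the phenol 12, which is treated with K2CO3 in MeOH as in the second stage of step 8 to reach 14.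

Step 9. Sulfamate formation may be slow at the tertiary hydroxyl, which sits on the concave face of the cis-fused bicycle and next to the lactone carbonyl, and its fragmentation gains no help from ionisation. The strained α-methylene lactone may also be lost to conjugate addition or oligomerisation, during its formation or during the hydroxide opening of step 10. The fallback moves the elimination to the open chain, so that no α-methylene lactone is formed; it sets out from 14 and rejoins at 18. Compound 14 is saponified (LiOH·H2O, THF/H2O, 0 °C) to lithium (2R)-2-hydroxy-2-[(2R,3S)-3-hydroxy-5-[(1S)-1-(tert-butyldimethylsilyloxy)ethyl]-2,3-dihydro-1-benzofuran-2-yl]propanoate F6. Methylation of the dry salt (MeI, DMF, rt) returns the open dihydroxy ester 13 under neutral conditions, and acetylation at once (Ac2O, pyridine, cat. DMAP, 0 °C) caps the secondary C3 hydroxyl to give methyl (2R)-2-[(2R,3S)-3-acetoxy-5-[(1S)-1-(tert-butyldimethylsilyloxy)ethyl]-2,3-dihydro-1-benzofuran-2-yl]-2-hydroxypropanoate F7, which can no longer lactonise. Dehydration with SOCl2 and pyridine (CH2Cl2, −10 → 0 °C) proceeds by E2 elimination of the tertiary chlorosulfite, in which proton removal from the unhindered methyl group should be preferred over the hindered C2–H, and delivers 18.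

Step 7. E/Z equilibration of the iminium ion through the cross-conjugated dienamine (deprotonation at the methyl group), weaker facial control at a β,β-disubstituted terminus, and loss of the small, hydrate-forming epoxy aldehyde on isolation may erode enantio- and diastereopurity or mass balance. The fallback epoxidises at the alcohol oxidation level with a chiral dioxirane, sets out from 9 and rejoins at 10. Luche reduction (NaBH4, CeCl3·7H2O, MeOH, −40 °C) gives methyl (2E)-4-hydroxy-2-methylbut-2-enoate F8. Shi epoxidation with the ester-compatible, acetate-bearing ketone catalyst of the L-fructose series (from L-sorbose; Oxone (2KHSO5·KHSO4·K2SO4), NaHCO3, MeCN/aqueous buffer, 0 °C) should, by the spiro transition-state model, give methyl (2R,3S)-3-(hydroxymethyl)-2-methyloxirane-2-carboxylate F9. Dess–Martin oxidation (CH2Cl2, NaHCO3, 0 °C) returns 10.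

**Further compounds**
F1 | step 8 | 2-bromo-4-[(1S)-1-(tert-butyldimethylsilyloxy)ethyl]phenol | Oc1ccc([C@H](C)O[Si](C)(C)C(C)(C)C)cc1Br
F2 | step 8 | 1-(allyloxy)-2-bromo-4-[(1S)-1-(tert-butyldimethylsilyloxy)ethyl]benzene | C=CCOc1ccc([C@H](C)O[Si](C)(C)C(C)(C)C)cc1Br
F3 | step 8 | {2-(allyloxy)-5-[(1S)-1-(tert-butyldimethylsilyloxy)ethyl]phenyl}lithium | [Li]c1cc(ccc1OCC=C)[C@H](C)O[Si](C)(C)C(C)(C)C
F4 | step 8 | {2-(allyloxy)-5-[(1S)-1-(tert-butyldimethylsilyloxy)ethyl]phenyl}tri(propan-2-yloxy)titanium | CC(C)O[Ti](OC(C)C)(OC(C)C)c1cc(ccc1OCC=C)[C@H](C)O[Si](C)(C)C(C)(C)C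
F5 | step 8 | methyl (2R,3S)-3-[(S)-{2-(allyloxy)-5-[(1S)-1-(tert-butyldimethylsilyloxy)ethyl]phenyl}(hydroxy)methyl]-2-methyloxirane-2-carboxylate | C=CCOc1ccc([C@H](C)O[Si](C)(C)C(C)(C)C)cc1[C@H](O)[C@@H]1O[C@@]1(C)C(=O)OC
F6 | step 9 | lithium (2R)-2-hydroxy-2-[(2R,3S)-3-hydroxy-5-[(1S)-1-(tert-butyldimethylsilyloxy)ethyl]-2,3-dihydro-1-benzofuran-2-yl]propanoate | [Li+].[O-]C(=O)[C@](C)(O)[C@@H]1Oc2ccc([C@H](C)O[Si](C)(C)C(C)(C)C)cc2[C@@H]1O
F7 | step 9 | methyl (2R)-2-[(2R,3S)-3-acetoxy-5-[(1S)-1-(tert-butyldimethylsilyloxy)ethyl]-2,3-dihydro-1-benzofuran-2-yl]-2-hydroxypropanoate | COC(=O)[C@](C)(O)[C@@H]1Oc2ccc([C@H](C)O[Si](C)(C)C(C)(C)C)cc2[C@@H]1OC(C)=O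
F8 | step 7 | methyl (2E)-4-hydroxy-2-methylbut-2-enoate | OC/C=C(\C)C(=O)OC
F9 | step 7 | methyl (2R,3S)-3-(hydroxymethyl)-2-methyloxirane-2-carboxylate | OC[C@@H]1O[C@@]1(C)C(=O)OC
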